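**Plan**
- Retrosynthesis: cut the C8–O ester bond (side-chain acid, attached with inversion at C8), then the ring bond C7–C8, then C3–C4 (C2=C3 from an alkyne), then the butenolide bond C7=C11 and the acyl bond C6–O.
- Enabling feature: the exocyclic methylene C13=C11 beside C7, with oxygen on C8, is the trace of an allyl transposition. A 3-(bromomethyl)butenolide (C13–Br, C11=C7, lactone ring O–C12–C11–C7–C6 already closed) can add through C7 to a C8 aldehyde.
- Forward: the epoxy alkyne (C8, C9, C10, C14, C1, C2, C3) and the iodovinyl butenolide (C4–C7, C11–C13, C15) are made separately, joined at C3–C4 and semi-hydrogenated. The five-membered lactone exists first; the ten-membered carbocycle is closed last at C7–C8.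
- Stereochemistry: C1/C10 from a Sharpless epoxidation and C6 from a catalytic asymmetric alkynylation. C7 and C8 both arise in the ring closure, under control of C6 and a chair transition state; C8 is then inverted in the Mitsunobu esterification.
- Olefin geometry: C4=C5 from hydroxyl-directed trans-hydroalumination/iodination, C2=C3 from cis-hydrogenation, the side chain from cis-hydroalumination of an ynoate.

Key step: step 16

Numbering remark: C1–C15 are the germacrane positions of the target (C6 lactone carbinol, C7 ring carbon bearing the methylene lactone, C8 acyloxy carbon, C1/C10 epoxide, C14 methyl on C10, C15 hydroxymethyl carbon on C4, C13 exocyclic methylene). C4=C5 is 4E by the CIP rules but cis within the ring (C3 and C6 on the same side).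

Assumption: the (R,R)-ProPhenol/zinc catalyst is taken to deliver the alkynyl group to the Re face of the enal in step 7; if the sense is opposite, the (S,S)-ligand is used.

**Route**

Step 1
Reactants: 1 tert-butyl(but-3-yn-1-yloxy)dimethylsilane
Product: 3 (E)-5-[(tert-butyldimethylsilyl)oxy]-3-methylpent-2-en-1-ol, via alkenyldimethylalane 2 (not isolated)
Conditions: Me3Al, Cp2ZrCl2 (25 mol %), CH2Cl2, 0 °C to rt; then (CH2O)n, THF, 0 °C to rt; aq. work-up
Reagents that add atoms: trimethylaluminium C[Al](C)C; paraformaldehyde (as formaldehyde) C=O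
Why: Zirconium-catalysed carboalumination (Negishi) adds methyl and aluminium syn across the terminal alkyne with aluminium on the terminal carbon, and hydroxymethylation of 2 with retention fixes the E geometry needed for the trans-epoxide.

Step 2
Reactants: 3 (E)-5-[(tert-butyldimethylsilyl)oxy]-3-methylpent-2-en-1-ol
Product: 4 [(2R,3R)-3-{2-[(tert-butyldimethylsilyl)oxy]ethyl}-3-methyloxiran-2-yl]methanol
Conditions: Ti(OiPr)4 (10 mol %), D-(−)-diethyl tartrate (12 mol %), t-BuOOH, 4 Å molecular sieves, CH2Cl2, −20 °C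
Reagents that add atoms: tert-butyl hydroperoxide CC(C)(C)OO
Why: Sharpless asymmetric epoxidation of the E-trisubstituted allylic alcohol with the D-tartrate delivers oxygen to the face that gives the (2R,3R)-epoxy alcohol (the antipode of the L-tartrate outcome known for geraniol-type alcohols), which sets C1 and C10 in one reagent-controlled event.

Step 3
Reactants: 4 [(2R,3R)-3-{2-[(tert-butyldimethylsilyl)oxy]ethyl}-3-methyloxiran-2-yl]methanol
Product: 5 (2S,3R)-3-{2-[(tert-butyldimethylsilyl)oxy]ethyl}-3-methyloxirane-2-carbaldehyde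
Conditions: Dess–Martin periodinane, CH2Cl2, 0 °C to rt
Reagents that add atoms: none
Why: Dess–Martin oxidation converts the primary epoxy alcohol to the aldehyde under neutral conditions that leave the epoxide and silyl ether intact (the descriptor at the aldehyde-bearing carbon changes only by priority).

Step 4
Reactants: 5 (2S,3R)-3-{2-[(tert-butyldimethylsilyl)oxy]ethyl}-3-methyloxirane-2-carbaldehyde
Product: 6 tert-butyl{2-[(2R,3R)-3-ethynyl-2-methyloxiran-2-yl]ethoxy}dimethylsilane
Conditions: dimethyl (1-diazo-2-oxopropyl)phosphonate, K2CO3, MeOH, 0 °C to rt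
Reagents that add atoms: dimethyl (1-diazo-2-oxopropyl)phosphonate CC(=O)C(=[N+]=[N-])P(=O)(OC)OC
Why: Seyferth–Gilbert homologation with the Ohira–Bestmann reagent turns the aldehyde into the terminal alkyne (the added carbon becomes C3) under mild carbonate conditions that do not epimerise the epoxide carbon.

Step 5
Reactants: 6 tert-butyl{2-[(2R,3R)-3-ethynyl-2-methyloxiran-2-yl]ethoxy}dimethylsilane
Product: 7 2-[(2R,3R)-3-ethynyl-2-methyloxiran-2-yl]ethan-1-ol
Conditions: TBAF, THF, 0 °C
Reagents that add atoms: none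
Why: Fluoride cleaves the primary silyl ether while only a robust alkynyl epoxide is present, so that no silyl group has to be removed later from the acid-sensitive dienyl epoxide.

Step 6
Reactants: 8 2-(bromomethyl)acrylic acid; 9 4-methoxybenzyl alcohol
Product: 10 2-{[(4-methoxybenzyl)oxy]methyl}acrylic acid
Conditions: NaH (2.2 equiv), THF, 0 °C to rt; then 1 M HCl to pH 3
Reagents that add atoms: none
Why: Williamson-type etherification in which the alkoxide of 9 displaces the allylic bromide of the carboxylate of 8 (SN2 and SN2' give the same product), the carboxylate shielding the acrylate from conjugate addition.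

Step 7
Reactants: 11 (E)-but-2-enal; 12 tert-butyldimethyl(prop-2-yn-1-yloxy)silane
Product: 14 (4S,5E)-1-[(tert-butyldimethylsilyl)oxy]hept-5-en-2-yn-4-ol, via alkynyl(methyl)zinc 13 (not isolated)
Conditions: 12, Me2Zn, (R,R)-ProPhenol ligand [2,6-bis{[(R)-2-(hydroxydiphenylmethyl)pyrrolidin-1-yl]methyl}-4-methylphenol] (20 mol %), Ph3P=O (40 mol %), toluene, 0 °C; then 11, 4 °C
Reagents that add atoms: none
Why: Zinc/ProPhenol-catalysed enantioselective alkynylation of an enal, an established substrate class for this reaction, sets C6 by delivery of alkynylzinc 13 to the Re face of the aldehyde to give the (S)-carbinol.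

Step 8
Reactants: 14 (4S,5E)-1-[(tert-butyldimethylsilyl)oxy]hept-5-en-2-yn-4-ol
Product: 16 (2Z,4S,5E)-1-[(tert-butyldimethylsilyl)oxy]-2-iodohepta-2,5-dien-4-ol, via cyclic alkenylaluminate 15 (not isolated)
Conditions: NaAlH2(OCH2CH2OMe)2 (Red-Al), THF, 0 °C; then I2, THF, −78 °C to 0 °C
Reagents that add atoms: iodine II
Why: Hydroxyl-directed trans-hydroalumination of the propargylic alcohol puts hydride on the proximal and aluminium on the distal alkyne carbon (cyclic aluminate 15), and iodinolysis with retention gives the Z-vinyl iodide with C6 and iodine (the later C3) cis, which is the ring-cis C4=C5 geometry.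

Step 9
Reactants: 16 (2Z,4S,5E)-1-[(tert-butyldimethylsilyl)oxy]-2-iodohepta-2,5-dien-4-ol; 10 2-{[(4-methoxybenzyl)oxy]methyl}acrylic acid
Product: 17 (2Z,4S,5E)-1-[(tert-butyldimethylsilyl)oxy]-2-iodohepta-2,5-dien-4-yl 2-{[(4-methoxybenzyl)oxy]methyl}prop-2-enoate
Conditions: DCC, DMAP (10 mol %), CH2Cl2, 0 °C to rt
Reagents that add atoms: none
Why: Steglich esterification acylates the secondary bis-allylic alcohol at oxygen, with retention at C6.

Step 10
Reactants: 17 (2Z,4S,5E)-1-[(tert-butyldimethylsilyl)oxy]-2-iodohepta-2,5-dien-4-yl 2-{[(4-methoxybenzyl)oxy]methyl}prop-2-enoate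
Product: 18 (5S)-5-[(1Z)-3-[(tert-butyldimethylsilyl)oxy]-2-iodoprop-1-en-1-yl]-3-{[(4-methoxybenzyl)oxy]methyl}furan-2(5H)-one
Conditions: second-generation Grubbs catalyst (H2IMes)(PCy3)Cl2Ru=CHPh (5 mol %), toluene (0.01 M), 80 °C
Reagents that add atoms: none
Why: Ring-closing metathesis between the propenyl group and the 1,1-disubstituted acrylate closes the butenolide (as known for methacrylates of allylic alcohols) with loss of propene, while the trisubstituted vinyl iodide is too hindered to engage the ruthenium carbene.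

Step 11
Reactants: 18 (5S)-5-[(1Z)-3-[(tert-butyldimethylsilyl)oxy]-2-iodoprop-1-en-1-yl]-3-{[(4-methoxybenzyl)oxy]methyl}furan-2(5H)-one
Product: 19 (5S)-5-[(1Z)-3-[(tert-butyldimethylsilyl)oxy]-2-iodoprop-1-en-1-yl]-3-(hydroxymethyl)furan-2(5H)-one
Conditions: DDQ, CH2Cl2/pH 7 buffer, 0 °C to rt
Reagents that add atoms: none
Why: Oxidative cleavage of the 4-methoxybenzyl ether by DDQ frees the C13 hydroxyl while no electron-rich diene or epoxide is yet present, and the C15 silyl ether is untouched.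

Step 12
Reactants: 19 (5S)-5-[(1Z)-3-[(tert-butyldimethylsilyl)oxy]-2-iodoprop-1-en-1-yl]-3-(hydroxymethyl)furan-2(5H)-one; 7 2-[(2R,3R)-3-ethynyl-2-methyloxiran-2-yl]ethan-1-ol
Product: 20 (5R)-5-[(1E)-2-{[(tert-butyldimethylsilyl)oxy]methyl}-4-[(2R,3R)-3-(2-hydroxyethyl)-3-methyloxiran-2-yl]but-1-en-3-yn-1-yl]-3-(hydroxymethyl)furan-2(5H)-one
Conditions: Pd(PPh3)2Cl2 (5 mol %), CuI (10 mol %), Et3N (3 equiv), THF, 0 °C to rt
Reagents that add atoms: none
Why: Sonogashira coupling joins vinyl iodide and terminal alkyne at C3–C4 with retention of alkene geometry (the C6 descriptor changes only by priority); little amine base and low temperature limit deprotonation at the butenolide γ-carbon C6.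

Step 13
Reactants: 20 (5R)-5-[(1E)-2-{[(tert-butyldimethylsilyl)oxy]methyl}-4-[(2R,3R)-3-(2-hydroxyethyl)-3-methyloxiran-2-yl]but-1-en-3-yn-1-yl]-3-(hydroxymethyl)furan-2(5H)-one
Product: 21 (5R)-5-[(1E,3Z)-2-{[(tert-butyldimethylsilyl)oxy]methyl}-4-[(2R,3R)-3-(2-hydroxyethyl)-3-methyloxiran-2-yl]buta-1,3-dien-1-yl]-3-(hydroxymethyl)furan-2(5H)-one
Conditions: H2 (1 atm), Pd on CaCO3 poisoned with Pb(OAc)2 (Lindlar catalyst), quinoline, EtOAc, rt; chromatography on Et3N-deactivated silica
Reagents that add atoms: none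
Why: Lindlar semi-hydrogenation adds hydrogen cis to the alkyne of the conjugated enyne and gives the 2Z-alkene of the Z,Z-diene, with quinoline to suppress over-reduction and hydrogenolysis of the allylic epoxide.

Step 14
Reactants: 21 (5R)-5-[(1E,3Z)-2-{[(tert-butyldimethylsilyl)oxy]methyl}-4-[(2R,3R)-3-(2-hydroxyethyl)-3-methyloxiran-2-yl]buta-1,3-dien-1-yl]-3-(hydroxymethyl)furan-2(5H)-one
Product: 22 (5R)-3-(bromomethyl)-5-[(1E,3Z)-2-{[(tert-butyldimethylsilyl)oxy]methyl}-4-[(2R,3R)-3-(2-hydroxyethyl)-3-methyloxiran-2-yl]buta-1,3-dien-1-yl]furan-2(5H)-one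
Conditions: NBS, Me2S, CH2Cl2, −20 °C to 0 °C; aq. work-up
Reagents that add atoms: N-bromosuccinimide O=C1CCC(=O)N1Br
Why: The Corey–Kim reagent converts allylic alcohols to bromides by SN2 attack of bromide on the alkoxysulfonium ion, whereas the saturated primary C8 alcohol only forms an alkoxysulfonium salt that reverts on aqueous work-up, so only the C13 hydroxyl is replaced, under neutral conditions.

Step 15
Reactants: 22 (5R)-3-(bromomethyl)-5-[(1E,3Z)-2-{[(tert-butyldimethylsilyl)oxy]methyl}-4-[(2R,3R)-3-(2-hydroxyethyl)-3-methyloxiran-2-yl]buta-1,3-dien-1-yl]furan-2(5H)-one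
Product: 23 2-[(2R,3R)-3-[(1Z,3E)-4-[(2R)-4-(bromomethyl)-5-oxo-2,5-dihydrofuran-2-yl]-3-{[(tert-butyldimethylsilyl)oxy]methyl}buta-1,3-dien-1-yl]-2-methyloxiran-2-yl]acetaldehyde
Conditions: Dess–Martin periodinane, NaHCO3, CH2Cl2, 0 °C; used at once
Reagents that add atoms: none
Why: Buffered Dess–Martin oxidation gives the β,γ-epoxy aldehyde without base that could open the epoxide by elimination and without touching the allylic bromide.

Step 16
Reactants: 23 2-[(2R,3R)-3-[(1Z,3E)-4-[(2R)-4-(bromomethyl)-5-oxo-2,5-dihydrofuran-2-yl]-3-{[(tert-butyldimethylsilyl)oxy]methyl}buta-1,3-dien-1-yl]-2-methyloxiran-2-yl]acetaldehyde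
Product: 25 (1R,6R,7R,8S,10R)-15-[(tert-butyldimethylsilyl)oxy]-1,10-epoxy-8-hydroxygermacra-2Z,4E,11(13)-trien-12,6-olide, via allylchromium dichloride 24 (not isolated)
Conditions: CrCl2 (10 equiv), THF, slow syringe-pump addition of 23 to a final 2 mM, rt; then H2O
Reagents that add atoms: none
Why: Two equivalents of CrCl2 reduce the allylic C13–Br bond by single-electron transfers to the trivalent allylchromium 24, which adds to the tethered aldehyde through its γ-carbon C7 (SE2') in a six-membered chair transition state, so that C7–C8 forms while the double bond moves to the exocyclic C11=C13 position and the butenolide becomes the α-methylene lactone. The closest known reactions are the intramolecular Nozaki–Hiyama–Kishi allylations that close ten-membered germacranolide rings from 2-(bromomethyl)alkenoates and the Barbier additions of 3-(bromomethyl)furan-2(5H)-ones to aldehydes. The ten-membered carbocycle closes in a 10-exo-trig carbonyl addition; the five-membered lactone is already present and only shifts its double bond. C7 is controlled by C6: the tether leaves C6 on one face of the planar butenolide and reaches C7 without eclipsing only from the opposite face, which gives the trans-fused 6,12-lactone. C8 is controlled by the chair: the butenolide ring locks C6 trans to C13 (an E-type γ-substituent, equatorial) and the tether places C9 equatorial and anti to C11, which should give the 7,8-anti (8S) alcohol, the C8 epimer of the target that step 20 inverts. The step needs ring closure to win over intermolecular addition and protonation of 24, secured by slow addition at high dilution, and γ- over α-attack, secured by the SE2' preference of allylchromium reagents and the larger ring that α-attack would require; divalent chromium should leave the epoxide, diene and silyl ether untouched.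

Step 17
Reactants: 26 ethyl but-2-ynoate
Product: 28 ethyl (Z)-2-(hydroxymethyl)but-2-enoate, via alkenyldiisobutylalane 27 (not isolated)
Conditions: iBu2AlH, N-methylmorpholine N-oxide, THF, 0 °C; then (CH2O)n, 0 °C to rt; aq. work-up
Reagents that add atoms: paraformaldehyde (as formaldehyde) C=O
Why: Conjugate hydroalumination of the ynoate (vinylalumination) adds hydride and aluminium cis to give the α-aluminio enoate 27 with methyl cis to the ester, and hydroxymethylation with retention gives the Z (angelate-type) geometry of the side chain.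

Step 18
Reactants: 28 ethyl (Z)-2-(hydroxymethyl)but-2-enoate
Product: 29 ethyl (Z)-2-{[(tert-butyldimethylsilyl)oxy]methyl}but-2-enoate
Conditions: TBSCl, imidazole, CH2Cl2, 0 °C to rt
Reagents that add atoms: tert-butyldimethylsilyl chloride CC(C)(C)[Si](C)(C)Cl
Why: Standard silylation of the primary allylic alcohol, which keeps it from competing in the later esterification.

Step 19
Reactants: 29 ethyl (Z)-2-{[(tert-butyldimethylsilyl)oxy]methyl}but-2-enoate
Product: 30 (Z)-2-{[(tert-butyldimethylsilyl)oxy]methyl}but-2-enoic acid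
Conditions: LiOH, THF/MeOH/H2O, 0 °C to rt; then 1 M HCl to pH 4 at 0 °C
Reagents that add atoms: lithium hydroxide [Li+].[OH-]
Why: Saponification of the ethyl ester at low temperature leaves the silyl ether and the Z geometry intact.

Step 20
Reactants: 25 (1R,6R,7R,8S,10R)-15-[(tert-butyldimethylsilyl)oxy]-1,10-epoxy-8-hydroxygermacra-2Z,4E,11(13)-trien-12,6-olide; 30 (Z)-2-{[(tert-butyldimethylsilyl)oxy]methyl}but-2-enoic acid
Product: 31 (1R,6R,7R,8R,10R)-15-[(tert-butyldimethylsilyl)oxy]-8-{[(Z)-2-{[(tert-butyldimethylsilyl)oxy]methyl}but-2-enoyl]oxy}-1,10-epoxygermacra-2Z,4E,11(13)-trien-12,6-olide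
Conditions: 30 (3 equiv), PPh3, DIAD, toluene, 0 °C to rt
Reagents that add atoms: none
Why: Mitsunobu esterification activates the 8S hydroxyl as an oxyphosphonium ion and the carboxylate of 30 displaces it by SN2 with inversion, which installs the side chain and the 8R configuration in one step; H7 is cis to the leaving group, so anti-elimination towards C7 is not available.

Step 21
Reactants: 31 (1R,6R,7R,8R,10R)-15-[(tert-butyldimethylsilyl)oxy]-8-{[(Z)-2-{[(tert-butyldimethylsilyl)oxy]methyl}but-2-enoyl]oxy}-1,10-epoxygermacra-2Z,4E,11(13)-trien-12,6-olide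
Product: 32 (1R,6R,7R,8R,10R)-1,10-epoxy-15-hydroxy-8-{[(Z)-2-(hydroxymethyl)but-2-enoyl]oxy}germacra-2Z,4E,11(13)-trien-12,6-olide (CNP0293319.2)
Conditions: HF·pyridine, pyridine, THF, 0 °C to rt
Reagents that add atoms: none
Why: Pyridine-buffered HF·pyridine removes both primary allylic silyl ethers and should neither open the vinyl epoxide nor add to the α-methylene lactone.

**Compound list**
1 | tert-butyl(but-3-yn-1-yloxy)dimethylsilane | C#CCCO[Si](C)(C)C(C)(C)C | starting material
2 | (E)-{4-[(tert-butyldimethylsilyl)oxy]-2-methylbut-1-en-1-yl}dimethylalane (not isolated) | C[Al](C)/C=C(\C)CCO[Si](C)(C)C(C)(C)C | intermediate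
3 | (E)-5-[(tert-butyldimethylsilyl)oxy]-3-methylpent-2-en-1-ol | OC/C=C(\C)CCO[Si](C)(C)C(C)(C)C | intermediate
4 | [(2R,3R)-3-{2-[(tert-butyldimethylsilyl)oxy]ethyl}-3-methyloxiran-2-yl]methanol | OC[C@H]1O[C@]1(C)CCO[Si](C)(C)C(C)(C)C | intermediate
5 | (2S,3R)-3-{2-[(tert-butyldimethylsilyl)oxy]ethyl}-3-methyloxirane-2-carbaldehyde | O=C[C@H]1O[C@]1(C)CCO[Si](C)(C)C(C)(C)C | intermediate
6 | tert-butyl{2-[(2R,3R)-3-ethynyl-2-methyloxiran-2-yl]ethoxy}dimethylsilane | C#C[C@H]1O[C@]1(C)CCO[Si](C)(C)C(C)(C)C | intermediate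
7 | 2-[(2R,3R)-3-ethynyl-2-methyloxiran-2-yl]ethan-1-ol | C#C[C@H]1O[C@]1(C)CCO | intermediate
8 | 2-(bromomethyl)acrylic acid | C=C(CBr)C(=O)O | starting material
9 | 4-methoxybenzyl alcohol | COc1ccc(CO)cc1 | starting material
10 | 2-{[(4-methoxybenzyl)oxy]methyl}acrylic acid | C=C(COCc1ccc(OC)cc1)C(=O)O | intermediate
11 | (E)-but-2-enal | C/C=C/C=O | starting material
12 | tert-butyldimethyl(prop-2-yn-1-yloxy)silane | C#CCO[Si](C)(C)C(C)(C)C | starting material
13 | methyl{3-[(tert-butyldimethylsilyl)oxy]prop-1-yn-1-yl}zinc (not isolated) | C[Zn]C#CCO[Si](C)(C)C(C)(C)C | intermediate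
14 | (4S,5E)-1-[(tert-butyldimethylsilyl)oxy]hept-5-en-2-yn-4-ol | O[C@@H](/C=C/C)C#CCO[Si](C)(C)C(C)(C)C | intermediate
15 | sodium cyclic alkenylaluminate: 2,2-bis(2-methoxyethoxy)-1,2-oxaluminol-3-ene from 14, Al on C4 and on the C6 oxygen (not isolated) | [Na+].COCCO[Al-]1(OCCOC)O[C@@H](/C=C/C)C=C1CO[Si](C)(C)C(C)(C)C | intermediate
16 | (2Z,4S,5E)-1-[(tert-butyldimethylsilyl)oxy]-2-iodohepta-2,5-dien-4-ol | O[C@@H](/C=C/C)/C=C(\I)CO[Si](C)(C)C(C)(C)C | intermediate
17 | (2Z,4S,5E)-1-[(tert-butyldimethylsilyl)oxy]-2-iodohepta-2,5-dien-4-yl 2-{[(4-methoxybenzyl)oxy]methyl}prop-2-enoate | C=C(COCc1ccc(OC)cc1)C(=O)O[C@@H](/C=C/C)/C=C(\I)CO[Si](C)(C)C(C)(C)C | intermediate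
18 | (5S)-5-[(1Z)-3-[(tert-butyldimethylsilyl)oxy]-2-iodoprop-1-en-1-yl]-3-{[(4-methoxybenzyl)oxy]methyl}furan-2(5H)-one | O=C1O[C@H](/C=C(\I)CO[Si](C)(C)C(C)(C)C)C=C1COCc1ccc(OC)cc1 | intermediate
19 | (5S)-5-[(1Z)-3-[(tert-butyldimethylsilyl)oxy]-2-iodoprop-1-en-1-yl]-3-(hydroxymethyl)furan-2(5H)-one | O=C1O[C@H](/C=C(\I)CO[Si](C)(C)C(C)(C)C)C=C1CO | intermediate
20 | (5R)-5-[(1E)-2-{[(tert-butyldimethylsilyl)oxy]methyl}-4-[(2R,3R)-3-(2-hydroxyethyl)-3-methyloxiran-2-yl]but-1-en-3-yn-1-yl]-3-(hydroxymethyl)furan-2(5H)-one | O=C1O[C@H](/C=C(CO[Si](C)(C)C(C)(C)C)\C#C[C@H]2O[C@]2(C)CCO)C=C1CO | intermediate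
21 | (5R)-5-[(1E,3Z)-2-{[(tert-butyldimethylsilyl)oxy]methyl}-4-[(2R,3R)-3-(2-hydroxyethyl)-3-methyloxiran-2-yl]buta-1,3-dien-1-yl]-3-(hydroxymethyl)furan-2(5H)-one | O=C1O[C@H](/C=C(CO[Si](C)(C)C(C)(C)C)\C=C/[C@H]2O[C@]2(C)CCO)C=C1CO | intermediate
22 | (5R)-3-(bromomethyl)-5-[(1E,3Z)-2-{[(tert-butyldimethylsilyl)oxy]methyl}-4-[(2R,3R)-3-(2-hydroxyethyl)-3-methyloxiran-2-yl]buta-1,3-dien-1-yl]furan-2(5H)-one | O=C1O[C@H](/C=C(CO[Si](C)(C)C(C)(C)C)\C=C/[C@H]2O[C@]2(C)CCO)C=C1CBr | intermediate
23 | 2-[(2R,3R)-3-[(1Z,3E)-4-[(2R)-4-(bromomethyl)-5-oxo-2,5-dihydrofuran-2-yl]-3-{[(tert-butyldimethylsilyl)oxy]methyl}buta-1,3-dien-1-yl]-2-methyloxiran-2-yl]acetaldehyde | O=C1O[C@H](/C=C(CO[Si](C)(C)C(C)(C)C)\C=C/[C@H]2O[C@]2(C)CC=O)C=C1CBr | intermediate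
24 | allylchromium dichloride of 23, CrCl2 unit on C13 in place of bromine (not isolated) | O=C1O[C@H](/C=C(CO[Si](C)(C)C(C)(C)C)\C=C/[C@H]2O[C@]2(C)CC=O)C=C1C[Cr](Cl)Cl | intermediate
25 | (1R,6R,7R,8S,10R)-15-[(tert-butyldimethylsilyl)oxy]-1,10-epoxy-8-hydroxygermacra-2Z,4E,11(13)-trien-12,6-olide | C=C1C(=O)O[C@@H]2/C=C(CO[Si](C)(C)C(C)(C)C)\C=C/[C@H]3O[C@]3(C)C[C@H](O)[C@@H]12 | intermediate
26 | ethyl but-2-ynoate | CC#CC(=O)OCC | starting material
27 | ethyl (E)-2-(diisobutylalumanyl)but-2-enoate, methyl cis to the ester (not isolated) | CCOC(=O)/C(=C\C)[Al](CC(C)C)CC(C)C | intermediate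
28 | ethyl (Z)-2-(hydroxymethyl)but-2-enoate | CCOC(=O)/C(=C\C)CO | intermediate
29 | ethyl (Z)-2-{[(tert-butyldimethylsilyl)oxy]methyl}but-2-enoate | CCOC(=O)/C(=C\C)CO[Si](C)(C)C(C)(C)C | intermediate
30 | (Z)-2-{[(tert-butyldimethylsilyl)oxy]methyl}but-2-enoic acid | OC(=O)/C(=C\C)CO[Si](C)(C)C(C)(C)C | intermediate
31 | (1R,6R,7R,8R,10R)-15-[(tert-butyldimethylsilyl)oxy]-8-{[(Z)-2-{[(tert-butyldimethylsilyl)oxy]methyl}but-2-enoyl]oxy}-1,10-epoxygermacra-2Z,4E,11(13)-trien-12,6-olide | C=C1C(=O)O[C@@H]2/C=C(CO[Si](C)(C)C(C)(C)C)\C=C/[C@H]3O[C@]3(C)C[C@@H](OC(=O)/C(=C\C)CO[Si](C)(C)C(C)(C)C)[C@@H]12 | intermediate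
32 | (1R,6R,7R,8R,10R)-1,10-epoxy-15-hydroxy-8-{[(Z)-2-(hydroxymethyl)but-2-enoyl]oxy}germacra-2Z,4E,11(13)-trien-12,6-olide (CNP0293319.2) | C=C1C(=O)O[C@@H]2/C=C(CO)\C=C/[C@H]3O[C@]3(C)C[C@@H](OC(=O)/C(=C\C)CO)[C@@H]12 | target

**Count**
Total steps: 21. Longest linear sequence: 12 steps (steps 7–16, 20, 21 from 11 and 12; equally steps 1–5, 12–16, 20, 21 from 1).

**Steps most likely to fail**

Step 16 (ring closure). The β,γ-epoxy aldehyde may eliminate to a γ-hydroxy enal, or the dienyl epoxide may be opened by the Lewis-acidic trivalent chromium salts, faster than the slow ring closure at high dilution; protonation of the allylchromium or intermolecular addition would then take over. The fallback closes the ring before the epoxide exists and makes C1/C10 by substrate-controlled epoxidation. It sets out from 3 (and uses 19) and comes back at 25. Oxidation of 3 with MnO2 would give (E)-5-[(tert-butyldimethylsilyl)oxy]-3-methylpent-2-enal F1. Colvin homologation (Me3SiCHN2, LiN(iPr)2, THF, −78 °C to rt) would give (E)-tert-butyldimethyl[(3-methylhex-3-en-5-yn-1-yl)oxy]silane F2, and TBAF would give (E)-3-methylhex-3-en-5-yn-1-ol F3. Sonogashira coupling of F3 with 19 as in step 12 would give the dienyne diol F4. Lindlar hydrogenation would give the (E,Z,Z)-triene diol F5, NBS/Me2S the allylic bromide F6, and Dess–Martin oxidation the β,γ-unsaturated aldehyde F7. F7 would be cyclised at once with CrCl2 as in step 16, with the same control of C7 and C8, to the macrocyclic triene alcohol F8. Epoxidation of F8 with mCPBA/NaHCO3 in CH2Cl2 at −20 °C should take place at the trisubstituted, most electron-rich C1=C10 bond from its exposed outer face. In germacra-1(10)-enolides this is expected to give the 1β,10α-epoxide, that is 25.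

Step 20 (Mitsunobu inversion). SN2 displacement at a secondary carbinol in the ten-membered ring may be slower than elimination of the oxyphosphonium ion towards C9, or the reaction may stall at the activated alcohol. The fallback corrects C8 by oxidation and reduction and then acylates with retention. It sets out from 25 and comes back at 31. Buffered Dess–Martin oxidation would give the 8-ketone (1R,6R,7S,10R)-15-[(tert-butyldimethylsilyl)oxy]-1,10-epoxy-8-oxogermacra-2Z,4E,11(13)-trien-12,6-olide F12, used cold and at once to avoid migration of the exocyclic double bond. Luche reduction (NaBH4, CeCl3·7H2O, MeOH, −78 °C) should deliver hydride to the α-face, opposite to C11 and the C14 methyl, and give the 8R alcohol (1R,6R,7R,8R,10R)-15-[(tert-butyldimethylsilyl)oxy]-1,10-epoxy-8-hydroxygermacra-2Z,4E,11(13)-trien-12,6-olide F13. Yamaguchi esterification with 30 (2,4,6-trichlorobenzoyl chloride, Et3N, then DMAP, toluene) would give 31. Should step 16 itself deliver the 8R alcohol, that material would enter this sequence at F13.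

Step 13 (semi-hydrogenation). Over-reduction of the conjugated diene, Z-to-E isomerisation, or hydrogenolysis of the propargylic/allylic epoxide C–O bond may compete with clean cis-addition. The fallback sets the 2Z geometry by olefination and joins C3–C4 by a stereoretentive Stille coupling, with no alkyne. It sets out from 5 and 19 and comes back at 21. Stork–Zhao olefination of 5 (Ph3P(CH2I)I, NaN(SiMe3)2, THF/DMPU, −78 °C) would give tert-butyl{2-[(2R,3R)-3-[(Z)-2-iodoethenyl]-2-methyloxiran-2-yl]ethoxy}dimethylsilane F9, and TBAF would give 2-[(2R,3R)-3-[(Z)-2-iodoethenyl]-2-methyloxiran-2-yl]ethan-1-ol F10. Stannylation of 19 (Me3SnSnMe3, Pd(PPh3)4, toluene, 80 °C) would give (5S)-5-[(1Z)-3-[(tert-butyldimethylsilyl)oxy]-2-(trimethylstannyl)prop-1-en-1-yl]-3-(hydroxymethyl)furan-2(5H)-one F11. Stille coupling of F10 with F11 (Pd2(dba)3, AsPh3, CuI, DMF, rt) would give 21 with retention at both alkenes.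

**Further compounds**
F1 | step 16 | (E)-5-[(tert-butyldimethylsilyl)oxy]-3-methylpent-2-enal | O=C/C=C(\C)CCO[Si](C)(C)C(C)(C)C
F2 | step 16 | (E)-tert-butyldimethyl[(3-methylhex-3-en-5-yn-1-yl)oxy]silane | C#C/C=C(\C)CCO[Si](C)(C)C(C)(C)C
F3 | step 16 | (E)-3-methylhex-3-en-5-yn-1-ol | C#C/C=C(\C)CCO
F4 | step 16 | (5R)-5-[(1E,5E)-2-{[(tert-butyldimethylsilyl)oxy]methyl}-8-hydroxy-6-methylocta-1,5-dien-3-yn-1-yl]-3-(hydroxymethyl)furan-2(5H)-one | O=C1O[C@H](/C=C(CO[Si](C)(C)C(C)(C)C)\C#C/C=C(\C)CCO)C=C1CO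
F5 | step 16 | (5R)-5-[(1E,3Z,5E)-2-{[(tert-butyldimethylsilyl)oxy]methyl}-8-hydroxy-6-methylocta-1,3,5-trien-1-yl]-3-(hydroxymethyl)furan-2(5H)-one | O=C1O[C@H](/C=C(CO[Si](C)(C)C(C)(C)C)\C=C/C=C(\C)CCO)C=C1CO
F6 | step 16 | (5R)-3-(bromomethyl)-5-[(1E,3Z,5E)-2-{[(tert-butyldimethylsilyl)oxy]methyl}-8-hydroxy-6-methylocta-1,3,5-trien-1-yl]furan-2(5H)-one | O=C1O[C@H](/C=C(CO[Si](C)(C)C(C)(C)C)\C=C/C=C(\C)CCO)C=C1CBr
F7 | step 16 | (3E,5Z,7E)-8-[(2R)-4-(bromomethyl)-5-oxo-2,5-dihydrofuran-2-yl]-7-{[(tert-butyldimethylsilyl)oxy]methyl}-3-methylocta-3,5,7-trienal | O=C1O[C@H](/C=C(CO[Si](C)(C)C(C)(C)C)\C=C/C=C(\C)CC=O)C=C1CBr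
F8 | step 16 | (6R,7R,8S)-15-[(tert-butyldimethylsilyl)oxy]-8-hydroxygermacra-1(10)E,2Z,4E,11(13)-tetraen-12,6-olide | C=C1C(=O)O[C@@H]2/C=C(CO[Si](C)(C)C(C)(C)C)\C=C/C=C(\C)C[C@H](O)[C@@H]12
F9 | step 13 | tert-butyl{2-[(2R,3R)-3-[(Z)-2-iodoethenyl]-2-methyloxiran-2-yl]ethoxy}dimethylsilane | I/C=C\[C@H]1O[C@]1(C)CCO[Si](C)(C)C(C)(C)C
F10 | step 13 | 2-[(2R,3R)-3-[(Z)-2-iodoethenyl]-2-methyloxiran-2-yl]ethan-1-ol | I/C=C\[C@H]1O[C@]1(C)CCO
F11 | step 13 | (5S)-5-[(1Z)-3-[(tert-butyldimethylsilyl)oxy]-2-(trimethylstannyl)prop-1-en-1-yl]-3-(hydroxymethyl)furan-2(5H)-one | O=C1O[C@H](/C=C(\[Sn](C)(C)C)CO[Si](C)(C)C(C)(C)C)C=C1CO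
F12 | step 20 | (1R,6R,7S,10R)-15-[(tert-butyldimethylsilyl)oxy]-1,10-epoxy-8-oxogermacra-2Z,4E,11(13)-trien-12,6-olide | C=C1C(=O)O[C@@H]2/C=C(CO[Si](C)(C)C(C)(C)C)\C=C/[C@H]3O[C@]3(C)CC(=O)[C@@H]12
F13 | step 20 | (1R,6R,7R,8R,10R)-15-[(tert-butyldimethylsilyl)oxy]-1,10-epoxy-8-hydroxygermacra-2Z,4E,11(13)-trien-12,6-olide | C=C1C(=O)O[C@@H]2/C=C(CO[Si](C)(C)C(C)(C)C)\C=C/[C@H]3O[C@]3(C)C[C@@H](O)[C@@H]12
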